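All constants are invented; the rest is arithmetic.

Follow the target.

| setting | alpha | gamma |
|---|---|---|
| starting material | 0.46 M (fed, over 10 min) | 0.46 M (fed, over 10 min) |
| partner | 0.506 M | 0.506 M |
| temperature | 35 °C | 15 °C |
| time | 10 min | 10 min |

    starting material + partner → target + by-product (k1 = 1.5 M⁻¹ min⁻¹, Ea1 = 73.0 kJ mol⁻¹)
    partner → decomposed reagent (k2 = 0.024 min⁻¹, Ea2 = 99.0 kJ mol⁻¹)
    target + by-product → side product (k3 = 0.11 M⁻¹ min⁻¹, Ea3 = 65.0 kJ mol⁻¹)
    (constants at 35 °C)

* which flask leads in share of target in all that became target or side product ("all alike" within 1.5 percentage points) (alpha / gamma / all alike)
* share of target in all that became target or side product, alpha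
* share of target in all that became target or side product, gamma

- at 35 °C the constants are as listed, elsewhere as the activation energies make them

Draw alpha first. The target curve starts flat, since the flask holds no starting material yet, and starting material climbs at the feed rate, 0.0460 M min⁻¹. Partner consumes it at 0.759 min⁻¹ per unit of starting material. Partner's own decay starts at 0.0121 M min⁻¹, slower than the feed, so drop that step. Step 1 uses partner mole for mole from a charge of 1.10 equivalents, so holding partner at its charge is a rough simplification that draws the curve too high. The knee lies at the lag, 1.32 min. Past it, on this simplified line, starting material levels near 0.0607 M and target rises straight at the feed rate, reaching 0.399 M at the end of the dose by my reckoning.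

Now draw gamma. Step 1 is slower by a factor of 7.2, so the lag grows to 9.52 min, close to the whole dose. The knee barely arrives, the curve bends upward throughout, and the same lag curve ends at 0.175 M, less than in alpha.

Target and by-product form together and are lost together, so they stay equal, and side product grows as the sum of target squared. For a straight rise that sum is the final square times the time over 3. Dividing by target gives the wear, side product per target, as target times the wear coefficient, step 3's constant times the time over 3: 0.367 M⁻¹ for alpha. For a rise going with the square of time, use 5, and step 3's constant reduced by 5.8: 0.0378 M⁻¹ for gamma. The share of target (the selectivity) is one over one plus the wear. That gives 87.2% for alpha and 99.3% for gamma.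

The forecast names gamma, with 90% for alpha and 99.4% for gamma, and says of alpha “roughly a tenth of it is lost”. My alpha figure lies lower, and my gamma figure matches.

The simulation gives 90.1% for alpha and 99.3% for gamma, so gamma leads.

Alpha ends with 0.281 M of target, less than my line, and with partner at 23.6% of its charge, and the coefficient on that amount of target gives a share of 90.7%. Take the neighbour with 0.20 M of partner, at alpha's temperature and time, and carry over 0.367 M⁻¹ as a rough coefficient: it was reckoned for a straight rise, and this neighbour's partner falls to 8.40% of its charge. It ends with 0.149 M of target, so by that coefficient the wear is 5.46% and the share 94.8%. The simulated neighbour gives 94.0%.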